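**Retrosynthetic overview**

1. Numbering: ring C1 (carbinol), C2, C3 (CHCl), C4 (CMeBr), C5, C6; side chain C7 (=CH2), C8, C9, C10 (carbinol), C11 (isopropenyl). Late stage: C7=CH2 by methylenation of a C7 ketone; C7–C8 by Weinreb ketone synthesis between a ring amide and a C8–C11 Grignard reagent whose C10 centre comes from a CBS reduction.
2. Halogens: C4–Br from the tertiary alcohol of a trans-chlorohydrin; C3–Cl from chloride opening of a 3,4-epoxide lying cis to the C7 carboxyl; that epoxide from bromolactonisation of (S)-1-hydroxy-4-methylcyclohex-3-ene-1-carboxylic acid.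
3. Key disconnection: C4–C5 and C1–C2 of that cyclohexene are cut together, giving a lithiated (S)-but-3-en-2-yl carbamate (C2–C3–C4 and the methyl) and a β-boryl ketone (C5–C6–C1–C7). Forward, a 1,2-metalate shift on boron makes C4–C5 and the resulting tertiary allylic boronic ester adds through C2 to the C1 ketone.
4. Enabling feature: the vicinal C3–Cl/C4–Br pair is a masked C3=C4 double bond, so the six-membered ring hides the homoallylic alcohol O–C1–C2–C3=C4. C4, fully substituted and 1,4 to C1, can carry boron, so a temporary C4–B···O–C1 bridge (a 2-oxa-3-borabicyclo[2.2.2]octene array) closes the ring and passes the C4 configuration on to C1.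
5. Rings in order: the carbocycle (step 4); then two temporary rings, the bromolactone (step 6) and the epoxide (step 8), each opened again (steps 8 and 9).

Key step: step 4

Assumption: as is usual for boronic esters, the lithiated carbamate is taken to be borylated at its α-carbon with retention and the 1,2-shift to go with inversion; were the first event invertive, (R)-but-3-en-2-ol would be used instead.

**Route**

Step 1
Reactants: 1 (S)-but-3-en-2-ol
Product: 2 (S)-but-3-en-2-yl N,N-diisopropylcarbamate
Conditions: NaH, i-Pr2NCOCl, THF, 0 °C → reflux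
Reagents that add atoms: N,N-diisopropylcarbamoyl chloride, CC(C)N(C(C)C)C(Cl)=O
Why: O-acylation of the sodium alkoxide (nucleophilic acyl substitution) should give the carbamate that later directs α-lithiation and acts as leaving group; the stereocentre is not touched.

Step 2
Reactants: 3 1-[(tert-butyldimethylsilyl)oxy]propan-2-one; 4 2-(iodomethyl)-4,4,5,5-tetramethyl-1,3,2-dioxaborolane
Product: 5 1-[(tert-butyldimethylsilyl)oxy]-4-(4,4,5,5-tetramethyl-1,3,2-dioxaborolan-2-yl)butan-2-one
Conditions: LiN(i-Pr)2, THF, −78 °C; then 4, −78 → 25 °C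
Reagents that add atoms: none
Why: Kinetic deprotonation at the methyl group (the less hindered, non-oxygenated α-carbon) gives the enolate, whose C-alkylation by the α-iodo boronic ester (through a boron ate complex and Matteson-type 1,2-shift) should give the β-boryl ketone.

Step 3
Reactants: 5 1-[(tert-butyldimethylsilyl)oxy]-4-(4,4,5,5-tetramethyl-1,3,2-dioxaborolan-2-yl)butan-2-one
Product: 6 tert-butyl{[2,2-dimethoxy-4-(4,4,5,5-tetramethyl-1,3,2-dioxaborolan-2-yl)butyl]oxy}dimethylsilane
Conditions: MeOSiMe3, Me3SiOSO2CF3 (cat.), CH2Cl2, −78 → −20 °C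
Reagents that add atoms: methoxytrimethylsilane, CO[Si](C)(C)C
Why: Aprotic silyl-triflate-catalysed ketalisation should mask the ketone against the organolithium of step 4 without touching the silyl ether or the boronic ester.

Step 4
Reactants: 2 (S)-but-3-en-2-yl N,N-diisopropylcarbamate; 6 tert-butyl{[2,2-dimethoxy-4-(4,4,5,5-tetramethyl-1,3,2-dioxaborolan-2-yl)butyl]oxy}dimethylsilane
Product: 12 (S)-1-(hydroxymethyl)-4-methylcyclohex-3-en-1-ol, via lithiated carbamate 7 (not isolated), via boron ate complex 8 (not isolated), via tertiary allylic boronic ester 9 (not isolated), via keto boronic ester 10 (not isolated), via O-boryl cyclohexenol 11 (not isolated)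
Conditions: s-BuLi, TMEDA, Et2O, −78 °C; then 6, −78 → 25 °C; then 1 M HCl (aq), THF, 25 → 40 °C
Reagents that add atoms: water, O
Why: Proposed new method: α-lithiation of 2 with retention (7) and capture by boronic ester 6 should give ate complex 8, in which C5 migrates from boron to C4 with inversion as the carbamate leaves (Matteson-type 1,2-metalate shift), forming C4–C5 and the tertiary allylic boronic ester 9; aqueous acid then frees the C1 ketone (10), which is attacked by the γ-carbon C2 of the allylboron unit through a closed six-membered transition state, forming C1–C2 and moving the double bond to C3=C4 (11), and hydrolysis of the B–O bond releases 12. The closest known chemistry is the lithiation–borylation of secondary allylic carbamates with in-flask allylboration of aldehydes, and the acid-accelerated allylboration of ketones; new is the intramolecular version onto a ketone tethered to the boron-bearing carbon. The carbocycle closes by 6-exo-trig addition to the carbonyl, and because the C4–B···O=C1 contact spans the 1,4-positions of the forming ring (a 2-oxa-3-borabicyclo[2.2.2]octene array) the ring passes through a boat with boron and oxygen on the same face. The one new stereocentre, C1, is therefore set by the configuration of C4, itself derived from (S)-1, in a 1,4-transfer of chirality that ends with C4 becoming planar and the temporary C–B bond being cleaved. The step needs α- rather than γ-borylation of 7 (favoured by TMEDA in Et2O and a boronic ester electrophile), migration rather than reversion of 8 (the allylic carbamate is a good leaving group) and a closed rather than open addition (no Lewis acid other than the proton is present, and protonation of a boronate oxygen accelerates the closed pathway). The ketone is carried as its dimethyl ketal until the C4–B bond is in place because the organolithium would otherwise add to it, and the silyl ether is lost in the same acidic treatment.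

Step 5
Reactants: 12 (S)-1-(hydroxymethyl)-4-methylcyclohex-3-en-1-ol
Product: 13 (S)-1-hydroxy-4-methylcyclohex-3-ene-1-carboxylic acid
Conditions: 2,2,6,6-tetramethylpiperidin-1-oxyl (cat.), NaClO2, NaOCl (cat.), MeCN–phosphate buffer (pH 6.7), 35 °C
Reagents that add atoms: sodium chlorite, [Na+].[O-]Cl=O
Why: Nitroxyl-catalysed oxidation with chlorite as terminal oxidant should take the primary alcohol through the aldehyde to the acid, while the tertiary alcohol cannot be oxidised and the catalytic amount of hypochlorite spares the trisubstituted alkene.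

Step 6
Reactants: 13 (S)-1-hydroxy-4-methylcyclohex-3-ene-1-carboxylic acid
Product: 14 (1S,4R,5R)-4-bromo-1-hydroxy-4-methyl-6-oxabicyclo[3.2.1]octan-7-one (lactone oxygen on C3 cis to the carboxyl carbon, bromine on C4 trans to it)
Conditions: NBS, NaHCO3, MeCN–H2O, 0 °C
Reagents that add atoms: N-bromosuccinimide, O=C1CCC(=O)N1Br
Why: Bromolactonisation: the carboxylate on the lower face of C1 opens the bromonium ion of the C3=C4 alkene in an anti addition, so oxygen goes to the lower face at C3 and bromine to the upper face at C4, both set by C1 through the temporary lactone ring; either regiochemical mode of lactone closure would lead to the same epoxide in step 8.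

Step 7
Reactants: 14 (1S,4R,5R)-4-bromo-1-hydroxy-4-methyl-6-oxabicyclo[3.2.1]octan-7-one
Product: 15 (1S,4R,5R)-4-bromo-4-methyl-1-[(triethylsilyl)oxy]-6-oxabicyclo[3.2.1]octan-7-one
Conditions: Et3SiOSO2CF3, 2,6-lutidine, CH2Cl2, 0 °C
Reagents that add atoms: triethylsilyl trifluoromethanesulfonate, CC[Si](CC)(CC)OS(=O)(=O)C(F)(F)F
Why: Silylation of the tertiary alcohol with the silyl triflate should block its oxygen so that it cannot attack C4 across the ring in the cationic steps 9 and 10 nor consume organometallic reagents later.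

Step 8
Reactants: 15 (1S,4R,5R)-4-bromo-4-methyl-1-[(triethylsilyl)oxy]-6-oxabicyclo[3.2.1]octan-7-one
Product: 17 (1S,3R,4S)-3,4-epoxy-N-methoxy-N,4-dimethyl-1-[(triethylsilyl)oxy]cyclohexane-1-carboxamide (epoxide cis to the amide, trans to the silyl ether), via bromohydrin amide 16 (not isolated)
Conditions: MeNH(OMe)·HCl, i-PrMgCl, THF, −20 → 0 °C; then K2CO3, MeOH, 25 °C
Reagents that add atoms: N,O-dimethylhydroxylamine hydrochloride, CNOC.Cl
Why: Aminolysis of the strained lactone by the magnesium amide gives the Weinreb amide and frees the C3 alkoxide, which on treatment with carbonate displaces the anti bromide at C4 (intramolecular Williamson etherification, inversion at C4), placing the epoxide on the lower face.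

Step 9
Reactants: 17 (1S,3R,4S)-3,4-epoxy-N-methoxy-N,4-dimethyl-1-[(triethylsilyl)oxy]cyclohexane-1-carboxamide
Product: 18 (1S,3S,4S)-3-chloro-4-hydroxy-N-methoxy-N,4-dimethyl-1-[(triethylsilyl)oxy]cyclohexane-1-carboxamide (Cl cis to the C1 oxygen, C4–OH trans to Cl)
Conditions: LiCl, AcOH, THF, 25 °C
Reagents that add atoms: lithium chloride, [Li+].[Cl-]
Why: Acid-assisted SN2 opening of the epoxide by chloride at the less substituted C3, which is also the trans-diaxial (Fürst–Plattner) mode in the conformer with the amide equatorial, should invert C3 and put chlorine on the upper face, leaving the tertiary alcohol at C4.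

Step 10
Reactants: 18 (1S,3S,4S)-3-chloro-4-hydroxy-N-methoxy-N,4-dimethyl-1-[(triethylsilyl)oxy]cyclohexane-1-carboxamide
Product: 19 (1S,3S,4S)-4-bromo-3-chloro-N-methoxy-N,4-dimethyl-1-[(triethylsilyl)oxy]cyclohexane-1-carboxamide
Conditions: Me3SiBr, CH2Cl2, −20 → 0 °C
Reagents that add atoms: bromotrimethylsilane, C[Si](C)(C)Br
Why: SN1 substitution of the tertiary alcohol: the anti-periplanar chlorine at C3 shields the upper face of the C4 cation (chloronium-type participation), so bromide should enter from the lower face with net retention, giving the trans-diaxial bromochloride, which is also the more stable epimer (bromine axial, methyl equatorial).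

Step 11
Reactants: 20 3-chloropropanoyl chloride; 21 isopropenylmagnesium bromide
Product: 22 5-chloro-2-methylpent-1-en-3-one
Conditions: CuBr·SMe2 (cat.), THF, −78 °C
Reagents that add atoms: none
Why: Copper-catalysed acylation of the alkenyl Grignard reagent by the acid chloride at low temperature should stop at the enone, because the organocopper species does not add to the ketone formed.

Step 12
Reactants: 22 5-chloro-2-methylpent-1-en-3-one
Product: 23 (R)-5-chloro-2-methylpent-1-en-3-ol
Conditions: (S)-1-methyl-3,3-diphenyltetrahydro-1H,3H-pyrrolo[1,2-c][1,3,2]oxazaborole (cat.), BH3·SMe2, THF, −30 °C; MeOH quench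
Reagents that add atoms: none
Why: Corey–Bakshi–Shibata reduction: with isopropenyl as the large and chloroethyl as the small substituent, the (S)-catalyst should deliver hydride to give the (R)-allylic alcohol, which sets C10.

Step 13
Reactants: 23 (R)-5-chloro-2-methylpent-1-en-3-ol
Product: 24 {[(3R)-5-chloro-2-methylpent-1-en-3-yl]oxy}triethylsilane
Conditions: Et3SiCl, imidazole, CH2Cl2, 0 → 25 °C
Reagents that add atoms: chlorotriethylsilane, CC[Si](Cl)(CC)CC
Why: Imidazole-assisted silylation protects the secondary alcohol as a triethylsilyl ether that should survive Grignard formation and is removed in the last step.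

Step 14
Reactants: 19 (1S,3S,4S)-4-bromo-3-chloro-N-methoxy-N,4-dimethyl-1-[(triethylsilyl)oxy]cyclohexane-1-carboxamide; 24 {[(3R)-5-chloro-2-methylpent-1-en-3-yl]oxy}triethylsilane
Product: 26 (4R)-1-[(1S,3S,4S)-4-bromo-3-chloro-4-methyl-1-(triethylsilyloxy)cyclohexyl]-5-methyl-4-(triethylsilyloxy)hex-5-en-1-one, via alkylmagnesium chloride 25 (not isolated)
Conditions: 24, Mg, THF, 50 °C; then 19, THF, −20 → 25 °C; aq NH4Cl
Reagents that add atoms: none
Why: Weinreb ketone synthesis: the Grignard reagent from magnesium insertion into the primary chloride adds once to the amide (chelated tetrahedral intermediate, no over-addition), and since the amide has no α-hydrogen and alkylmagnesium halides neither exchange with nor readily eliminate tertiary bromides at low temperature, C7–C8 should form with both halogens intact.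

Step 15
Reactants: 26 (4R)-1-[(1S,3S,4S)-4-bromo-3-chloro-4-methyl-1-(triethylsilyloxy)cyclohexyl]-5-methyl-4-(triethylsilyloxy)hex-5-en-1-one
Product: 27 {[(3R)-6-[(1S,3S,4S)-4-bromo-3-chloro-4-methyl-1-(triethylsilyloxy)cyclohexyl]-2-methylhepta-1,6-dien-3-yl]oxy}triethylsilane
Conditions: Cp2Ti(μ-CH2)(μ-Cl)AlMe2, pyridine, THF–toluene, −40 → 0 °C
Reagents that add atoms: Tebbe reagent Cp2Ti(μ-CH2)(μ-Cl)AlMe2, C[Al-]1(C)C[Ti]([Cl+]1)(C1C=CC=C1)C1C=CC=C1
Why: Tebbe methylenation: the weakly basic titanium methylidene should convert the hindered C7 ketone into the 1,1-disubstituted alkene by [2+2] cycloaddition–cycloreversion, without the E2 loss of HBr that a phosphorus ylide would risk.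

Step 16
Reactants: 27 {[(3R)-6-[(1S,3S,4S)-4-bromo-3-chloro-4-methyl-1-(triethylsilyloxy)cyclohexyl]-2-methylhepta-1,6-dien-3-yl]oxy}triethylsilane
Product: 28 (1S,3S,4S)-4-bromo-3-chloro-1-[(5R)-5-hydroxy-6-methylhepta-1,6-dien-2-yl]-4-methylcyclohexan-1-ol (target)
Conditions: HF·pyridine, pyridine, THF, 0 → 25 °C
Reagents that add atoms: none
Why: Fluoride-mediated cleavage of both triethylsilyl ethers under buffered, weakly acidic conditions should free the secondary and tertiary alcohols without ionising the tertiary allylic carbinol or eliminating the tertiary bromide.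

**Compound list**

1 | (S)-but-3-en-2-ol | C[C@H](O)C=C | starting material
2 | (S)-but-3-en-2-yl N,N-diisopropylcarbamate | C[C@H](OC(=O)N(C(C)C)C(C)C)C=C | intermediate
3 | 1-[(tert-butyldimethylsilyl)oxy]propan-2-one | CC(=O)CO[Si](C)(C)C(C)(C)C | starting material
4 | 2-(iodomethyl)-4,4,5,5-tetramethyl-1,3,2-dioxaborolane | ICB1OC(C)(C)C(C)(C)O1 | starting material
5 | 1-[(tert-butyldimethylsilyl)oxy]-4-(4,4,5,5-tetramethyl-1,3,2-dioxaborolan-2-yl)butan-2-one | CC(C)(C)[Si](C)(C)OCC(=O)CCB1OC(C)(C)C(C)(C)O1 | intermediate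
6 | tert-butyl{[2,2-dimethoxy-4-(4,4,5,5-tetramethyl-1,3,2-dioxaborolan-2-yl)butyl]oxy}dimethylsilane | COC(CO[Si](C)(C)C(C)(C)C)(CCB1OC(C)(C)C(C)(C)O1)OC | intermediate
7 | (S)-2-lithiobut-3-en-2-yl N,N-diisopropylcarbamate (lithium in place of the carbinol hydrogen of 2) | C[C@]([Li])(OC(=O)N(C(C)C)C(C)C)C=C | intermediate
8 | lithium boron ate complex of 7 with 6 (boron on the former carbinol carbon, retention) | [Li+].C[C@](OC(=O)N(C(C)C)C(C)C)(C=C)[B-]1(CCC(OC)(OC)CO[Si](C)(C)C(C)(C)C)OC(C)(C)C(C)(C)O1 | intermediate
9 | tert-butyl{[(5S)-2,2-dimethoxy-5-methyl-5-(4,4,5,5-tetramethyl-1,3,2-dioxaborolan-2-yl)hept-6-en-1-yl]oxy}dimethylsilane | COC(CO[Si](C)(C)C(C)(C)C)(OC)CC[C@](C)(C=C)B1OC(C)(C)C(C)(C)O1 | intermediate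
10 | (5S)-1-hydroxy-5-methyl-5-(4,4,5,5-tetramethyl-1,3,2-dioxaborolan-2-yl)hept-6-en-2-one | OCC(=O)CC[C@](C)(C=C)B1OC(C)(C)C(C)(C)O1 | intermediate
11 | 2-{[(1S)-1-(hydroxymethyl)-4-methylcyclohex-3-en-1-yl]oxy}-4,4,5,5-tetramethyl-1,3,2-dioxaborolane | OC[C@]1(OB2OC(C)(C)C(C)(C)O2)CCC(C)=CC1 | intermediate
12 | (S)-1-(hydroxymethyl)-4-methylcyclohex-3-en-1-ol | OC[C@]1(O)CCC(C)=CC1 | intermediate
13 | (S)-1-hydroxy-4-methylcyclohex-3-ene-1-carboxylic acid | OC(=O)[C@]1(O)CCC(C)=CC1 | intermediate
14 | (1S,4R,5R)-4-bromo-1-hydroxy-4-methyl-6-oxabicyclo[3.2.1]octan-7-one | O=C2[C@]1(O)CC[C@](Br)(C)[C@H](O2)C1 | intermediate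
15 | (1S,4R,5R)-4-bromo-4-methyl-1-[(triethylsilyl)oxy]-6-oxabicyclo[3.2.1]octan-7-one | O=C2[C@]1(O[Si](CC)(CC)CC)CC[C@](Br)(C)[C@H](O2)C1 | intermediate
16 | (1S,3R,4R)-4-bromo-3-hydroxy-N-methoxy-N,4-dimethyl-1-[(triethylsilyl)oxy]cyclohexane-1-carboxamide | CON(C)C(=O)[C@]1(O[Si](CC)(CC)CC)CC[C@](Br)(C)[C@H](O)C1 | intermediate
17 | (1S,3R,4S)-3,4-epoxy-N-methoxy-N,4-dimethyl-1-[(triethylsilyl)oxy]cyclohexane-1-carboxamide | CON(C)C(=O)[C@]1(O[Si](CC)(CC)CC)CC[C@]2(C)O[C@@H]2C1 | intermediate
18 | (1S,3S,4S)-3-chloro-4-hydroxy-N-methoxy-N,4-dimethyl-1-[(triethylsilyl)oxy]cyclohexane-1-carboxamide | CON(C)C(=O)[C@]1(O[Si](CC)(CC)CC)CC[C@](C)(O)[C@@H](Cl)C1 | intermediate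
19 | (1S,3S,4S)-4-bromo-3-chloro-N-methoxy-N,4-dimethyl-1-[(triethylsilyl)oxy]cyclohexane-1-carboxamide | CON(C)C(=O)[C@]1(O[Si](CC)(CC)CC)CC[C@](C)(Br)[C@@H](Cl)C1 | intermediate
20 | 3-chloropropanoyl chloride | O=C(Cl)CCCl | starting material
21 | isopropenylmagnesium bromide (prop-1-en-2-ylmagnesium bromide) | C=C(C)[Mg]Br | starting material
22 | 5-chloro-2-methylpent-1-en-3-one | C=C(C)C(=O)CCCl | intermediate
23 | (R)-5-chloro-2-methylpent-1-en-3-ol | C=C(C)[C@H](O)CCCl | intermediate
24 | {[(3R)-5-chloro-2-methylpent-1-en-3-yl]oxy}triethylsilane | C=C(C)[C@H](O[Si](CC)(CC)CC)CCCl | intermediate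
25 | [(3R)-4-methyl-3-(triethylsilyloxy)pent-4-en-1-yl]magnesium chloride | C=C(C)[C@H](O[Si](CC)(CC)CC)CC[Mg]Cl | intermediate
26 | (4R)-1-[(1S,3S,4S)-4-bromo-3-chloro-4-methyl-1-(triethylsilyloxy)cyclohexyl]-5-methyl-4-(triethylsilyloxy)hex-5-en-1-one | C=C(C)[C@H](O[Si](CC)(CC)CC)CCC(=O)[C@]1(O[Si](CC)(CC)CC)CC[C@](C)(Br)[C@@H](Cl)C1 | intermediate
27 | {[(3R)-6-[(1S,3S,4S)-4-bromo-3-chloro-4-methyl-1-(triethylsilyloxy)cyclohexyl]-2-methylhepta-1,6-dien-3-yl]oxy}triethylsilane | C=C(C)[C@H](O[Si](CC)(CC)CC)CCC(=C)[C@]1(O[Si](CC)(CC)CC)CC[C@](C)(Br)[C@@H](Cl)C1 | intermediate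
28 | (1S,3S,4S)-4-bromo-3-chloro-1-[(5R)-5-hydroxy-6-methylhepta-1,6-dien-2-yl]-4-methylcyclohexan-1-ol | C=C(C)[C@H](O)CCC(=C)[C@]1(O)CC[C@](C)(Br)[C@@H](Cl)C1 | target

**Step count**

Total step count: 16.
Longest linear sequence: 12 steps (3 → 5 → 6 → 12 → 13 → 14 → 15 → 17 → 18 → 19 → 26 → 27 → 28; steps 2–10 and 14–16).

**Steps most likely to fail**

Step 4 (carries the label). What may go wrong: borylation of the lithiated carbamate at its γ-carbon, protodeboronation of the tertiary allylic boronic ester during the acidic unmasking, or ring closure through an open transition state that erodes the transfer of chirality from C4 to C1. Fallback, known chemistry only, setting out from 1 and coming back at 13: 1 is esterified with [(4-methoxybenzyl)oxy]acetic acid (DCC, 4-(dimethylamino)pyridine, CH2Cl2) to (S)-but-3-en-2-yl 2-[(4-methoxybenzyl)oxy]acetate F1. Its lithium enolate (LiN(i-Pr)2, THF–DMPU, −78 °C) is alkylated with 4-iodo-2-methylbut-1-ene to (S)-but-3-en-2-yl 2-[(4-methoxybenzyl)oxy]-5-methylhex-5-enoate F2, used as the mixture of epimers at the new centre. A chelate-controlled Ireland–Claisen rearrangement (KN(SiMe3)2, Me3SiCl, toluene, −78 → 25 °C; chair with the carbinol methyl equatorial, ether oxygen cis to the enolate oxygen) should form C1–C2 and set C1, giving (2S,4E)-2-[(4-methoxybenzyl)oxy]-2-(3-methylbut-3-en-1-yl)hex-4-enoic acid F3. Ring-closing metathesis with the second-generation Grubbs catalyst (H2IMes)(PCy3)Cl2Ru=CHPh closes C3=C4 to (S)-1-[(4-methoxybenzyl)oxy]-4-methylcyclohex-3-ene-1-carboxylic acid F4, and DDQ (CH2Cl2–H2O) removes the benzyl ether to give 13. This fallback builds the ring in two operations instead of one.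

Step 10. What may go wrong: ionisation at C4 ending in elimination to alkenes, capture of the cation by the amide oxygen, or migration of chlorine with scrambling of the two halogens. Fallback, setting out from 17 and coming back at 19: the epoxide 17 is isomerised with Et2AlN(C9H18) (diethylaluminum 2,2,6,6-tetramethylpiperidide, toluene, 0 °C), which removes a proton from the C4 methyl group and keeps the C3–O bond, to the allylic alcohol (1S,3R)-3-hydroxy-N-methoxy-N-methyl-4-methylidene-1-[(triethylsilyl)oxy]cyclohexane-1-carboxamide F5. Appel chlorination (PPh3, CCl4) should replace the allylic hydroxyl with inversion to give the upper-face chloride (1S,3S)-3-chloro-N-methoxy-N-methyl-4-methylidene-1-[(triethylsilyl)oxy]cyclohexane-1-carboxamide F6. Mukaiyama-type hydrogen-atom-transfer hydrobromination (Co(C5H7O2)2 (cat.), t-BuOOH, Et3SiH, TsBr) then adds hydrogen to the exocyclic CH2 and traps the tertiary C4 radical with bromine anti to the axial chlorine, giving 19 without a cation at C4.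

Step 14. What may go wrong: slow addition to the hindered amide carbonyl on a fully substituted carbon, giving time for base-induced loss of HBr from the tertiary bromide, or 1,3-elimination within the γ-silyloxy Grignard reagent before it adds. Fallback, setting out from 19 and coming back at 26: 19 is reduced with i-Bu2AlH (CH2Cl2, −78 °C) to the aldehyde (1S,3S,4S)-4-bromo-3-chloro-4-methyl-1-[(triethylsilyl)oxy]cyclohexane-1-carbaldehyde F7. F7 should accept the Grignard reagent 25 already at −78 °C to give the secondary carbinol (4R)-1-[(1S,3S,4S)-4-bromo-3-chloro-4-methyl-1-(triethylsilyloxy)cyclohexyl]-5-methyl-4-(triethylsilyloxy)hex-5-en-1-ol F8 (either epimer at the new carbinol centre serves), and Dess–Martin periodinane oxidises F8 to 26.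

**Further compounds**

F1 | step 4 | (S)-but-3-en-2-yl 2-[(4-methoxybenzyl)oxy]acetate | C=C[C@H](C)OC(=O)COCc1ccc(OC)cc1
F2 | step 4 | (S)-but-3-en-2-yl 2-[(4-methoxybenzyl)oxy]-5-methylhex-5-enoate (both epimers at C2 of the acid part) | C=C[C@H](C)OC(=O)C(CCC(C)=C)OCc1ccc(OC)cc1
F3 | step 4 | (2S,4E)-2-[(4-methoxybenzyl)oxy]-2-(3-methylbut-3-en-1-yl)hex-4-enoic acid | OC(=O)[C@](C/C=C/C)(OCc1ccc(OC)cc1)CCC(C)=C
F4 | step 4 | (S)-1-[(4-methoxybenzyl)oxy]-4-methylcyclohex-3-ene-1-carboxylic acid | OC(=O)[C@]1(OCc2ccc(OC)cc2)CCC(C)=CC1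
F5 | step 10 | (1S,3R)-3-hydroxy-N-methoxy-N-methyl-4-methylidene-1-[(triethylsilyl)oxy]cyclohexane-1-carboxamide | CON(C)C(=O)[C@]1(O[Si](CC)(CC)CC)CCC(=C)[C@H](O)C1
F6 | step 10 | (1S,3S)-3-chloro-N-methoxy-N-methyl-4-methylidene-1-[(triethylsilyl)oxy]cyclohexane-1-carboxamide | CON(C)C(=O)[C@]1(O[Si](CC)(CC)CC)CCC(=C)[C@@H](Cl)C1
F7 | step 14 | (1S,3S,4S)-4-bromo-3-chloro-4-methyl-1-[(triethylsilyl)oxy]cyclohexane-1-carbaldehyde | O=C[C@]1(O[Si](CC)(CC)CC)CC[C@](C)(Br)[C@@H](Cl)C1
F8 | step 14 | (4R)-1-[(1S,3S,4S)-4-bromo-3-chloro-4-methyl-1-(triethylsilyloxy)cyclohexyl]-5-methyl-4-(triethylsilyloxy)hex-5-en-1-ol (both epimers at C1 of the chain) | C=C(C)[C@H](O[Si](CC)(CC)CC)CCC(O)[C@]1(O[Si](CC)(CC)CC)CC[C@](C)(Br)[C@@H](Cl)C1
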